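What stays the same within the scatter across the earlier runs is the fraction of the charge not yet standing as target at a given time. At 2.50 min, larch with 0.13 M of substrate reads 5.1 % of target and elm with 0.30 M reads 4.8 %, against a scatter of 0.5 percentage points.

| flask | substrate | solid reagent | remark | time |
|---|---|---|---|---|
| larch | 0.13 M | 0.14 M | run made earlier |  |
| elm | 0.30 M | 0.14 M | run made earlier |  |
| maple | 0.20 M | 0.28 M | run made earlier |  |
| flask | 0.20 M | 0.140 M |  | 4.0 min |

- larch (time / min: target / %): 0.667: 0.9; 1.33: 2.1; 2.00: 3.1; 2.50: 5.1
- elm (time / min: target / %): 0.667: 0; 1.33: 1.6; 2.00: 2.4; 2.50: 4.8
- maple (time / min: target / %): 0.667: 0.7; 1.33: 2.5; 2.00: 3.7; 2.50: 4.8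

(readings scatter by 0.5 percentage points)

- as a solid, counted per litre of solution: solid reagent
- the analysis behind the earlier runs scatters by 0.5 percentage points, standard deviation
- at the start none of the solid reagent is in solution

- eta: doubling the dissolution coefficient of the solid reagent, all else as stated
- epsilon: doubling the solubility of the solid reagent, all else as stated

* the target standing at 4.0 min, as a percentage of the substrate charged
* the change that raises the amount of target at 4.0 min, in percent of the substrate charged most ("none" if none brings more than 2 percentage points) (eta / epsilon / none)
* amount of target at 4.0 min, in percent of the substrate charged, after eta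

So we treat the substrate as pseudo-first-order and work with the fraction left. Maple, with 0.28 M of solid reagent, reads 4.8 %, so at this reading the solid load does not show and we pool the three runs. The exposure, minus the logarithm of the fraction left, is 0.0502 at that time.

Take the main step first, with dissolved reagent at a fixed level: exposure grows with time, and 4.0 min gives 7.72 % of target. Now add dissolving. Nothing is in solution at the start, so the level rises with time, exposure grows with its square, and the target becomes 12.1 %. Last comes the solubility ceiling, which bends the square back towards the line, and we commit to the middle, 9.90 %.

Doubling the solubility doubles the dissolved level at each moment while solid remains, so the fraction left is squared and the target reaches 18.8 %. Doubling the dissolution coefficient speeds the early rise under the same ceiling, so we take the middle again, 14.4 %, and choose epsilon.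

The forecast gives 8 %, epsilon and 8.7 % after eta, lower than ours on eta, holding that “the rate is then set by solubility, not by the solid load”.

The flask gives 10.5 % of target, epsilon as the best change, and 16.2 % after eta.

    substrate + partner → target (k = 0.0190 M⁻¹ s⁻¹)
    solid reagent ⇌ partner, rate k2*(cs2 - [partner]) while solid is left; crystals form when [partner] > cs2 (solubility = 0.0920 M, k = 0.00410 s⁻¹)
    target ⇌ isomer of the product (K = 5.90, k = 9.40 × 10⁻⁴ s⁻¹)

At 2.00 min the partner in this flask stood at 31.9 % of saturation. The exposure 0.0502 puts the same flask, read at 2.5 min, at 4.90 % of target, and that neighbour gives 5.22 %. Doubling this flask's exposure, 0.121 from the substrate left, 89 %, promises 10 points more substrate turned over by doubled solubility, and the simulated gain in target is 9.4 points.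

The earlier runs and the new flask stem from a simulated flask with constants of no real substance.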